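**Retrosynthetic overview**

- The target is read as the cis (2S,3S) 3-acyloxy-2-isopropenyl-2,3-dihydrobenzofuran with 5-acetyl and 6-hydroxyl groups and a (Z)-4-acetoxy-2-methylbut-2-enoate on O3. The phenol is freed last from a PMB ether, the Z side chain is cut at its C=C bond (Still–Gennari olefination of a C3 phosphonopropionate with 2-oxoethyl acetate), and the isopropenyl group comes from a tertiary alcohol.
- The strategy rests on the dihydrofuran ring O1–C2–C3–C3a–C7a fused to the resorcinol-derived benzene ring. Its two bonds to the arene side, C3a–C3 and O1–C2, are cut together, so that the C3 carbinol, the C2 ether carbon and the neighbouring oxygen-bearing C(CH3)2 carbon become (R)-3,3-dimethyloxirane-2-carbaldehyde, and the arene becomes 4-hydroxyacetophenone with its 2-oxygen blocked as a PMB ether.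
- Ring order: the benzene ring is bought with 2,4-dihydroxyacetophenone; the dihydrofuran ring is the only ring made and closes in the key step.
- The epoxy aldehyde comes from 3-methylbut-2-en-1-ol by asymmetric epoxidation and oxidation; the phenol comes from 2,4-dihydroxyacetophenone by allylation, PMB protection and deallylation.

Key step: step 6

Remark: the phosphonate esters made in steps 8 and 9 carry an uncontrolled stereocentre at the phosphorus-bearing carbon and are drawn without a descriptor there; both epimers converge in step 11, where that carbon becomes sp2.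

**Route**

Step 1
Reactants: 1 2,4-dihydroxyacetophenone
Product: 2 1-[4-(allyloxy)-2-hydroxyphenyl]ethanone
Conditions: allyl bromide (1.05 equiv), K2CO3, acetone, reflux
Reagents that add atoms: allyl bromide, C=CCBr
Why: Williamson ether synthesis; the 2-hydroxyl is locked in a hydrogen bond to the acetyl carbonyl, so with one equivalent of allyl bromide the more acidic and more nucleophilic 4-phenoxide should be alkylated selectively.

Step 2
Reactants: 2 1-[4-(allyloxy)-2-hydroxyphenyl]ethanone
Product: 3 1-[4-(allyloxy)-2-[(4-methoxybenzyl)oxy]phenyl]ethanone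
Conditions: PMBCl, K2CO3, Bu4NI (cat.), DMF, 60 °C
Reagents that add atoms: 4-methoxybenzyl chloride, COc1ccc(CCl)cc1
Why: Williamson ether synthesis on the remaining chelated phenol, which needs the polar solvent, iodide catalysis and gentle heating; the allyl aryl ether and the ketone are inert to K2CO3.

Step 3
Reactants: 3 1-[4-(allyloxy)-2-[(4-methoxybenzyl)oxy]phenyl]ethanone
Product: 4 1-[4-hydroxy-2-[(4-methoxybenzyl)oxy]phenyl]ethanone
Conditions: Pd(PPh3)4 (cat.), morpholine, THF, rt
Reagents that add atoms: none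
Why: Tsuji–Trost deallylation; zerovalent palladium ionises the allyl aryl ether (the para-acyl phenoxide is a good leaving group) and morpholine captures the π-allyl fragment, while the PMB ether and the ketone are not touched.

Step 4
Reactants: 5 3-methylbut-2-en-1-ol
Product: 6 (S)-(3,3-dimethyloxiran-2-yl)methanol
Conditions: Ti(OiPr)4 (cat.), L-(+)-diethyl tartrate (cat.), t-BuOOH, 4 Å MS, CH2Cl2, −20 °C
Reagents that add atoms: tert-butyl hydroperoxide, CC(C)(C)OO
Why: Sharpless asymmetric epoxidation; the titanium L-(+)-tartrate catalyst delivers the peroxide oxygen to one enantiotopic face of the allylic alcohol and sets the single stereocentre as S.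

Step 5
Reactants: 6 (S)-(3,3-dimethyloxiran-2-yl)methanol
Product: 7 (R)-3,3-dimethyloxirane-2-carbaldehyde
Conditions: PhI(OAc)2, TEMPO (cat.), CH2Cl2, 0 °C to rt; used as a dried solution
Reagents that add atoms: none
Why: Oxoammonium (TEMPO) oxidation of a primary alcohol to the aldehyde under neutral conditions that leave the epoxide and its stereocentre intact (the descriptor changes from S to R only through the priority rules); the volatile aldehyde is not distilled.

Step 6
Reactants: 4 1-[4-hydroxy-2-[(4-methoxybenzyl)oxy]phenyl]ethanone; 7 (R)-3,3-dimethyloxirane-2-carbaldehyde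
Product: 10 1-[(2R,3S)-3-hydroxy-2-(2-hydroxypropan-2-yl)-6-[(4-methoxybenzyl)oxy]-2,3-dihydro-1-benzofuran-5-yl]ethanone, via titanium aryloxide 8 (not isolated), via anti epoxy alcohol 9 (not isolated)
Conditions: Ti(OiPr)4 (1.0 equiv), toluene, rt, then evaporation (removes i-PrOH); 7 (1.2 equiv), CH2Cl2, −20 °C to rt; then MeOH, K2CO3, 45 °C
Reagents that add atoms: none
Why: Proposed new method: the aryloxide ArOTi(OiPr)3 binds the aldehyde oxygen and hands the carbonyl carbon to its own ortho carbon through a closed six-membered transition state (C3a–C3), the dienone re-aromatises to a titanium-chelated salicyl-type alkoxide, and once methanolic K2CO3 has stripped the titanium the free phenoxide attacks the epoxide CH carbon (O1–C2). The closest known reaction types are the ortho-specific hydroxyalkylation of magnesium and titanium phenoxides with chiral α-oxygenated aldehydes and the base-induced cyclisation of 2-(2,3-epoxy-3-methylbutyl)phenols (acyl-substituted ones included) to 2-(2-hydroxypropan-2-yl)-2,3-dihydrobenzofurans; what has not been shown is their union in one flask with an α,β-epoxy aldehyde on an acyl-deactivated phenoxide. The dihydrofuran ring closes 5-exo-tet with inversion at the epoxide carbon. C3 is set by Felkin–Anh addition anti to the epoxide C–O bond, which the bulky, non-chelating triisopropoxytitanium centre should favour, and C2 is relayed from the enantiopure epoxide by the SN2 inversion, so that the anti adduct ends as the cis 2,3-disubstituted ring. The step needs attack at the ring carbon para to the PMB ether and not at the carbon flanked by the two oxygens, which the bulk of the PMB group secures, and 5-exo opening at the secondary carbon and not 6-endo opening at the tertiary one, which is secured by removing the Lewis acidic titanium before warming so that the closure runs under basic SN2 conditions.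

Step 7
Reactants: 11 ethyl 2-[bis(2,2,2-trifluoroethoxy)phosphoryl]propanoate
Product: 12 2-[bis(2,2,2-trifluoroethoxy)phosphoryl]propanoic acid
Conditions: LiOH·H2O (1.05 equiv), THF/H2O, 0 °C; then 1 M HCl
Reagents that add atoms: lithium hydroxide, [Li+].[OH-]
Why: Ester saponification; one equivalent of hydroxide at 0 °C should attack the activated carboxylic ester in preference to phosphorus, and the carboxylate formed protects the trifluoroethyl phosphonate from further attack.

Step 8
Reactants: 10 1-[(2R,3S)-3-hydroxy-2-(2-hydroxypropan-2-yl)-6-[(4-methoxybenzyl)oxy]-2,3-dihydro-1-benzofuran-5-yl]ethanone; 12 2-[bis(2,2,2-trifluoroethoxy)phosphoryl]propanoic acid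
Product: 13 (2R,3S)-5-acetyl-2-(2-hydroxypropan-2-yl)-6-[(4-methoxybenzyl)oxy]-2,3-dihydro-1-benzofuran-3-yl 2-[bis(2,2,2-trifluoroethoxy)phosphoryl]propanoate
Conditions: DCC, DMAP (cat.), CH2Cl2, 0 °C to rt
Reagents that add atoms: none
Why: Steglich esterification; the carbodiimide-activated phosphonoacetic acid acylates the secondary C3 hydroxyl while the tertiary hydroxyl is too hindered to react, and C2 and C3 are not touched.

Step 9
Reactants: 13 (2R,3S)-5-acetyl-2-(2-hydroxypropan-2-yl)-6-[(4-methoxybenzyl)oxy]-2,3-dihydro-1-benzofuran-3-yl 2-[bis(2,2,2-trifluoroethoxy)phosphoryl]propanoate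
Product: 15 (2S,3S)-5-acetyl-6-[(4-methoxybenzyl)oxy]-2-(prop-1-en-2-yl)-2,3-dihydro-1-benzofuran-3-yl 2-[bis(2,2,2-trifluoroethoxy)phosphoryl]propanoate, via sulfamate ester 14 (not isolated)
Conditions: Burgess reagent, THF, rt to 50 °C
Reagents that add atoms: none
Why: Burgess dehydration; the tertiary alcohol becomes a sulfamate ester that eliminates by a syn (Ei) pathway, for which the six methyl hydrogens are statistically and sterically favoured over the single C2–H, so the isopropenyl group should form under neutral conditions that spare the ester, the PMB ether and both stereocentres (C2 becomes S only through the priority rules).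

Step 10
Reactants: 16 (Z)-but-2-ene-1,4-diyl diacetate
Product: 18 2-oxoethyl acetate, via ozonide 17 (not isolated)
Conditions: O3, CH2Cl2, −78 °C; then Me2S, −78 °C to rt
Reagents that add atoms: ozone, [O-][O+]=O
Why: Ozonolysis with reductive work-up; the symmetric alkene is cleaved to two molecules of the same aldehyde, and dimethyl sulfide reduces the ozonide without touching the acetate.

Step 11
Reactants: 15 (2S,3S)-5-acetyl-6-[(4-methoxybenzyl)oxy]-2-(prop-1-en-2-yl)-2,3-dihydro-1-benzofuran-3-yl 2-[bis(2,2,2-trifluoroethoxy)phosphoryl]propanoate; 18 2-oxoethyl acetate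
Product: 20 (2S,3S)-5-acetyl-6-[(4-methoxybenzyl)oxy]-2-(prop-1-en-2-yl)-2,3-dihydro-1-benzofuran-3-yl (2Z)-4-(acetyloxy)-2-methylbut-2-enoate, via potassium phosphonate 19 (not isolated)
Conditions: KN(SiMe3)2 (0.95 equiv), 18-crown-6, THF, −78 °C; then 18, −78 °C
Reagents that add atoms: none
Why: Still–Gennari olefination; the phosphonate C–H is by far the strongest carbon acid present and is the one deprotonated, and the electron-poor bis(trifluoroethyl) phosphonate collapses under kinetic control to the Z-trisubstituted enoate, so the geometry is set on the substrate without any isomerisable activated acid.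

Step 12
Reactants: 20 (2S,3S)-5-acetyl-6-[(4-methoxybenzyl)oxy]-2-(prop-1-en-2-yl)-2,3-dihydro-1-benzofuran-3-yl (2Z)-4-(acetyloxy)-2-methylbut-2-enoate
Product: 21 (2S,3S)-5-acetyl-6-hydroxy-2-(prop-1-en-2-yl)-2,3-dihydro-1-benzofuran-3-yl (2Z)-4-(acetyloxy)-2-methylbut-2-enoate
Conditions: DDQ, CH2Cl2/pH 7 buffer, 0 °C to rt
Reagents that add atoms: none
Why: Oxidative PMB ether cleavage; DDQ abstracts hydride from the electron-rich p-methoxybenzyl position and water hydrolyses the oxocarbenium ion to the phenol, while the acyl-deactivated benzofuran ring, the alkenes and the esters should not be oxidised.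

**Compound list**

1 | 2,4-dihydroxyacetophenone | CC(=O)c1ccc(O)cc1O | starting material
2 | 1-[4-(allyloxy)-2-hydroxyphenyl]ethanone | CC(=O)c1ccc(OCC=C)cc1O | intermediate
3 | 1-[4-(allyloxy)-2-[(4-methoxybenzyl)oxy]phenyl]ethanone | CC(=O)c1ccc(OCC=C)cc1OCc2ccc(OC)cc2 | intermediate
4 | 1-[4-hydroxy-2-[(4-methoxybenzyl)oxy]phenyl]ethanone | CC(=O)c1ccc(O)cc1OCc2ccc(OC)cc2 | intermediate
5 | 3-methylbut-2-en-1-ol | CC(C)=CCO | starting material
6 | (S)-(3,3-dimethyloxiran-2-yl)methanol | OC[C@@H]1OC1(C)C | intermediate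
7 | (R)-3,3-dimethyloxirane-2-carbaldehyde | O=C[C@@H]1OC1(C)C | intermediate
8 | triisopropoxytitanium 4-acetyl-3-[(4-methoxybenzyl)oxy]phenoxide, ArOTi(OiPr)3 (formed in the flask) | CC(=O)c1ccc(O[Ti](OC(C)C)(OC(C)C)OC(C)C)cc1OCc2ccc(OC)cc2 | intermediate
9 | 1-[4-hydroxy-5-[(S)-[(S)-3,3-dimethyloxiran-2-yl](hydroxy)methyl]-2-[(4-methoxybenzyl)oxy]phenyl]ethanone (anti adduct, formed in the flask) | CC(=O)c1cc([C@H](O)[C@@H]2OC2(C)C)c(O)cc1OCc3ccc(OC)cc3 | intermediate
10 | 1-[(2R,3S)-3-hydroxy-2-(2-hydroxypropan-2-yl)-6-[(4-methoxybenzyl)oxy]-2,3-dihydro-1-benzofuran-5-yl]ethanone | CC(C)(O)[C@@H]1Oc2cc(OCc3ccc(OC)cc3)c(C(C)=O)cc2[C@@H]1O | intermediate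
11 | ethyl 2-[bis(2,2,2-trifluoroethoxy)phosphoryl]propanoate (racemic) | CCOC(=O)C(C)P(=O)(OCC(F)(F)F)OCC(F)(F)F | starting material
12 | 2-[bis(2,2,2-trifluoroethoxy)phosphoryl]propanoic acid (racemic) | CC(C(=O)O)P(=O)(OCC(F)(F)F)OCC(F)(F)F | intermediate
13 | (2R,3S)-5-acetyl-2-(2-hydroxypropan-2-yl)-6-[(4-methoxybenzyl)oxy]-2,3-dihydro-1-benzofuran-3-yl 2-[bis(2,2,2-trifluoroethoxy)phosphoryl]propanoate (both epimers at the phosphonate carbon) | CC(C)(O)[C@@H]1Oc2cc(OCc3ccc(OC)cc3)c(C(C)=O)cc2[C@@H]1OC(=O)C(C)P(=O)(OCC(F)(F)F)OCC(F)(F)F | intermediate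
14 | triethylammonium salt of the tertiary N-(methoxycarbonyl)sulfamate ester of 13 (formed in the flask) | COC(=O)[N-]S(=O)(=O)OC(C)(C)[C@@H]1Oc2cc(OCc3ccc(OC)cc3)c(C(C)=O)cc2[C@@H]1OC(=O)C(C)P(=O)(OCC(F)(F)F)OCC(F)(F)F.CC[NH+](CC)CC | intermediate
15 | (2S,3S)-5-acetyl-6-[(4-methoxybenzyl)oxy]-2-(prop-1-en-2-yl)-2,3-dihydro-1-benzofuran-3-yl 2-[bis(2,2,2-trifluoroethoxy)phosphoryl]propanoate (both epimers at the phosphonate carbon) | C=C(C)[C@@H]1Oc2cc(OCc3ccc(OC)cc3)c(C(C)=O)cc2[C@@H]1OC(=O)C(C)P(=O)(OCC(F)(F)F)OCC(F)(F)F | intermediate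
16 | (Z)-but-2-ene-1,4-diyl diacetate | CC(=O)OC/C=C\COC(C)=O | starting material
17 | 3,5-bis(acetoxymethyl)-1,2,4-trioxolane (ozonide, formed in the flask) | CC(=O)OCC1OOC(COC(C)=O)O1 | intermediate
18 | 2-oxoethyl acetate | CC(=O)OCC=O | intermediate
19 | potassium salt of the phosphonate carbanion of 15 (formed in the flask) | C=C(C)[C@@H]1Oc2cc(OCc3ccc(OC)cc3)c(C(C)=O)cc2[C@@H]1OC(=O)[C-](C)P(=O)(OCC(F)(F)F)OCC(F)(F)F.[K+] | intermediate
20 | (2S,3S)-5-acetyl-6-[(4-methoxybenzyl)oxy]-2-(prop-1-en-2-yl)-2,3-dihydro-1-benzofuran-3-yl (2Z)-4-(acetyloxy)-2-methylbut-2-enoate | C=C(C)[C@@H]1Oc2cc(OCc3ccc(OC)cc3)c(C(C)=O)cc2[C@@H]1OC(=O)/C(C)=C\COC(C)=O | intermediate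
21 | (2S,3S)-5-acetyl-6-hydroxy-2-(prop-1-en-2-yl)-2,3-dihydro-1-benzofuran-3-yl (2Z)-4-(acetyloxy)-2-methylbut-2-enoate (CNP0273504.2) | C=C(C)[C@@H]1Oc2cc(O)c(C(C)=O)cc2[C@@H]1OC(=O)/C(C)=C\COC(C)=O | target

**Step count and risks**

Total step count: 12. Longest linear sequence: 8 steps (steps 1, 2, 3, 6, 8, 9, 11 and 12, from 2,4-dihydroxyacetophenone).

Steps most likely to fail:

1. Step 6 (Proposed new method). The acetyl-deactivated aryloxide may add too slowly for the sensitive aldehyde to survive, the addition may lose its anti preference, or the titanium-bound epoxy alkoxide may open at the tertiary carbon before the base takes over. The fallback uses known chemistry, sets out from 4 and 7 and comes back at 10; it makes the C–C bond by an organochromium addition instead of by the phenoxide. Iodination of 4 with N-iodosuccinimide (MeCN, rt), ortho to the hydroxyl and para to the PMB ether, should give 1-[4-hydroxy-5-iodo-2-[(4-methoxybenzyl)oxy]phenyl]ethanone F1. TBSCl and imidazole in DMF should give 1-[4-[(tert-butyldimethylsilyl)oxy]-5-iodo-2-[(4-methoxybenzyl)oxy]phenyl]ethanone F2. Nozaki–Hiyama–Kishi coupling of F2 with 7 (CrCl2, NiCl2 cat., DMF, rt), which tolerates the methyl ketone, is expected to give mainly the Felkin–Anh alcohol 1-[4-[(tert-butyldimethylsilyl)oxy]-5-[(S)-[(S)-3,3-dimethyloxiran-2-yl](hydroxy)methyl]-2-[(4-methoxybenzyl)oxy]phenyl]ethanone F3. Bu4NF in THF then removes the silyl group, and the phenoxide set free closes the dihydrofuran ring by the same 5-exo epoxide opening, which returns to 10.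

2. Step 11. The base may enolise the aryl methyl ketone or attack the acetate of the aldehyde, or Z selectivity may erode with the bulky ester. The fallback sets out from 10 and comes back at 20; it makes the Z acid first and attaches it by esterification. 3-Methylfuran-2(5H)-one (commercial, CC1=CCOC1=O) is opened with NaOH (1 equiv, H2O/MeOH) to sodium (Z)-4-hydroxy-2-methylbut-2-enoate F4, whose geometry is fixed by the lactone. Alkylation of the dry salt with 4-methoxybenzyl chloride in DMF should give 4-methoxybenzyl (Z)-4-hydroxy-2-methylbut-2-enoate F5, which is acetylated at once (Ac2O, pyridine, DMAP cat.) to 4-methoxybenzyl (Z)-4-acetoxy-2-methylbut-2-enoate F6. CF3CO2H and anisole in CH2Cl2 at 0 °C should free (Z)-4-acetoxy-2-methylbut-2-enoic acid F7. Yamaguchi esterification of 10 with F7 (2,4,6-trichlorobenzoyl chloride, Et3N, THF; then DMAP, toluene, rt) should give (2R,3S)-5-acetyl-2-(2-hydroxypropan-2-yl)-6-[(4-methoxybenzyl)oxy]-2,3-dihydro-1-benzofuran-3-yl (2Z)-4-(acetyloxy)-2-methylbut-2-enoate F8, and Burgess dehydration of F8 under the conditions of step 9 leads to 20.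

3. Step 9. Elimination may run toward C2–H (enol ether, then loss of the C3 ester and aromatisation), or the neighbouring ester may take part in ionisation of the sulfamate. The fallback sets out from 10 and comes back at 15; it dehydrates before acylation, on a substrate without a C3 ester and by a base-induced anti elimination. TESCl and imidazole (CH2Cl2, 0 °C) should silylate only the secondary hydroxyl of 10 to give 1-[(2R,3S)-2-(2-hydroxypropan-2-yl)-6-[(4-methoxybenzyl)oxy]-3-[(triethylsilyl)oxy]-2,3-dihydro-1-benzofuran-5-yl]ethanone F9. SOCl2 and pyridine at 0 °C (chlorosulfite, E2 by pyridine at a methyl group) should give 1-[(2S,3S)-6-[(4-methoxybenzyl)oxy]-2-(prop-1-en-2-yl)-3-[(triethylsilyl)oxy]-2,3-dihydro-1-benzofuran-5-yl]ethanone F10. Bu4NF buffered with AcOH in THF should give 1-[(2S,3S)-3-hydroxy-6-[(4-methoxybenzyl)oxy]-2-(prop-1-en-2-yl)-2,3-dihydro-1-benzofuran-5-yl]ethanone F11, which is esterified with 12 under the conditions of step 8 to reach 15.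

Further compounds
F1 | step 6 | 1-[4-hydroxy-5-iodo-2-[(4-methoxybenzyl)oxy]phenyl]ethanone | CC(=O)c1cc(I)c(O)cc1OCc2ccc(OC)cc2
F2 | step 6 | 1-[4-[(tert-butyldimethylsilyl)oxy]-5-iodo-2-[(4-methoxybenzyl)oxy]phenyl]ethanone | CC(=O)c1cc(I)c(O[Si](C)(C)C(C)(C)C)cc1OCc2ccc(OC)cc2
F3 | step 6 | 1-[4-[(tert-butyldimethylsilyl)oxy]-5-[(S)-[(S)-3,3-dimethyloxiran-2-yl](hydroxy)methyl]-2-[(4-methoxybenzyl)oxy]phenyl]ethanone | CC(=O)c1cc([C@H](O)[C@@H]2OC2(C)C)c(O[Si](C)(C)C(C)(C)C)cc1OCc3ccc(OC)cc3
F4 | step 11 | sodium (Z)-4-hydroxy-2-methylbut-2-enoate | [Na+].[O-]C(=O)/C(C)=C\CO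
F5 | step 11 | 4-methoxybenzyl (Z)-4-hydroxy-2-methylbut-2-enoate | COc1ccc(COC(=O)/C(C)=C\CO)cc1
F6 | step 11 | 4-methoxybenzyl (Z)-4-acetoxy-2-methylbut-2-enoate | COc1ccc(COC(=O)/C(C)=C\COC(C)=O)cc1
F7 | step 11 | (Z)-4-acetoxy-2-methylbut-2-enoic acid | OC(=O)/C(C)=C\COC(C)=O
F8 | step 11 | (2R,3S)-5-acetyl-2-(2-hydroxypropan-2-yl)-6-[(4-methoxybenzyl)oxy]-2,3-dihydro-1-benzofuran-3-yl (2Z)-4-(acetyloxy)-2-methylbut-2-enoate | CC(C)(O)[C@@H]1Oc2cc(OCc3ccc(OC)cc3)c(C(C)=O)cc2[C@@H]1OC(=O)/C(C)=C\COC(C)=O
F9 | step 9 | 1-[(2R,3S)-2-(2-hydroxypropan-2-yl)-6-[(4-methoxybenzyl)oxy]-3-[(triethylsilyl)oxy]-2,3-dihydro-1-benzofuran-5-yl]ethanone | CC(C)(O)[C@@H]1Oc2cc(OCc3ccc(OC)cc3)c(C(C)=O)cc2[C@@H]1O[Si](CC)(CC)CC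
F10 | step 9 | 1-[(2S,3S)-6-[(4-methoxybenzyl)oxy]-2-(prop-1-en-2-yl)-3-[(triethylsilyl)oxy]-2,3-dihydro-1-benzofuran-5-yl]ethanone | C=C(C)[C@@H]1Oc2cc(OCc3ccc(OC)cc3)c(C(C)=O)cc2[C@@H]1O[Si](CC)(CC)CC
F11 | step 9 | 1-[(2S,3S)-3-hydroxy-6-[(4-methoxybenzyl)oxy]-2-(prop-1-en-2-yl)-2,3-dihydro-1-benzofuran-5-yl]ethanone | C=C(C)[C@@H]1Oc2cc(OCc3ccc(OC)cc3)c(C(C)=O)cc2[C@@H]1O
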